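Numbering: ring C1 (stereocentre), C2, C3=C4(Me), C5, C6, C7=C8(CO2H), C9, C10, C11=C12(Me), C13, C14; side chain C15(Me)=C16, C17, C18=C19Me2.
Enabling feature: the 14-membered carbocycle is a regular head-to-tail C25 isoprenoid chain bent back on itself. Ring bond C1-C2 ties the allylic terminus C2 of the Z C3=C4 unit to C1 of what would be the C1=C15 trisubstituted alkene of the open chain, and tertiary C15 can carry the charge.
Cuts, in retrosynthetic order: O-Me of the ester; C1-C2 (with a hydrogen put back on C16, which opens the ring to an achiral pentaenyl diphosphate); C2-O(diphosphate); C7=C8; C8-C9; C9=C10 (one-carbon homologation of farnesal).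
Forward: farnesol is lengthened by C9 to an iodide that alkylates a phosphonoacetate at C8. Neryl acetate is trimmed to the C2-C7 aldehyde, and an HWE reaction joins the two at C7=C8. The C2 end becomes the diphosphate, the only ring closes at C1-C2 in the cyclase step, and saponification ends the route.
Stereochemistry: E C11=C12 and E C1=C15 come from farnesol, Z C3=C4 from neryl acetate, and C7=C8 (C6 and C9 cis, which is E by CIP because CO2R outranks C9) from the HWE step. C1 (R) and E C15=C16 are imposed by the chiral active site on an achiral substrate.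
Key step: step 12

Assumption: 19 is handled as its trisammonium salt, and a cyclase variant of the required selectivity is taken to be reachable by directed evolution of a cembrene-forming class one scaffold.

Step 1
Reactants: 1 (2E,6E)-farnesol
Product: 2 (2E,6E)-farnesal
Conditions: TEMPO (2,2,6,6-tetramethylpiperidin-1-oxyl, cat.), PhI(OAc)2, CH2Cl2, 0 °C to rt
Reagents that add atoms: none
Why: The oxoammonium (TEMPO) oxidation of a primary allylic alcohol stops at the enal and is known to leave the geometry of the neighbouring trisubstituted alkene intact.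

Step 2
Reactants: 2 (2E,6E)-farnesal
Product: 3 (3E,7E)-4,8,12-trimethyltrideca-1,3,7,11-tetraene
Conditions: Ph3PCH3Br, n-BuLi, THF, 0 °C; then 2, -78 °C to rt
Reagents that add atoms: methyltriphenylphosphonium bromide, C[P+](c1ccccc1)(c1ccccc1)c1ccccc1.[Br-]
Why: Wittig methylenation of the enal with the non-stabilised ylide brings in carbon C9 and should give the terminal 1,3-diene without touching the E alkenes.

Step 3
Reactants: 3 (3E,7E)-4,8,12-trimethyltrideca-1,3,7,11-tetraene
Product: 5 (3E,7E)-homofarnesol (4,8,12-trimethyltrideca-3,7,11-trien-1-ol), via B-homofarnesyl-9-BBN 4 (not isolated)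
Conditions: 9-BBN, THF, 0 °C to rt; then NaOH, H2O2, 0 °C
Reagents that add atoms: hydrogen peroxide, OO (oxygen of 5); 9-BBN, [BH]1C2CCCC1CCC2 (boron framework, in 4 only)
Why: In this hydroboration-oxidation the bulky borane adds only to the monosubstituted alkene with boron on terminal C9, a selectivity established for 1,3-dienes of this terpene type, so the trisubstituted alkenes should survive.

Step 4
Reactants: 5 (3E,7E)-homofarnesol
Product: 6 (3E,7E)-homofarnesyl iodide
Conditions: I2, PPh3, imidazole, CH2Cl2, 0 °C
Reagents that add atoms: iodine, II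
Why: The Appel-type iodination converts the unhindered primary alcohol by SN2 displacement of the oxyphosphonium group under near-neutral conditions that do not isomerise the alkenes.

Step 5
Reactants: 6 (3E,7E)-homofarnesyl iodide; 7 methyl 2-(diethoxyphosphoryl)acetate
Product: 9 methyl (5E,9E)-2-(diethoxyphosphoryl)-6,10,14-trimethylpentadeca-5,9,13-trienoate (racemic), via sodium phosphonoacetate enolate 8 (not isolated)
Conditions: 7 (slight excess), NaH, DMF, 0 °C; then 6, 50 °C
Reagents that add atoms: sodium hydride, [Na+].[H-] (sodium, in 8 only)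
Why: SN2 alkylation of the soft, weakly basic phosphonoacetate anion with a primary iodide forms C8-C9, and the excess of 7 should hold back dialkylation and elimination.

Step 6
Reactants: 10 neryl acetate
Product: 11 6,7-epoxyneryl acetate (racemic)
Conditions: mCPBA, CH2Cl2, 0 °C
Reagents that add atoms: 3-chloroperoxybenzoic acid, O=C(OO)c1cccc(Cl)c1
Why: The Prilezhaev epoxidation picks the electron-rich distal alkene because the allylic acetate deactivates C3=C4, and the racemic stereocentre formed is destroyed in step 7.

Step 7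
Reactants: 11 6,7-epoxyneryl acetate
Product: 13 (Z)-3-methyl-6-oxohex-2-enyl acetate, via 6,7-diol 12 (not isolated)
Conditions: H5IO6, THF/H2O, 0 °C
Reagents that add atoms: water, O (oxygen in 12 only; it leaves again with acetone)
Why: Acid-catalysed epoxide hydrolysis followed by Malaprade glycol cleavage in the same flask removes the isopropylidene carbons as acetone and should give the C2-C7 aldehyde with the Z alkene and the acetate unchanged.

Step 8
Reactants: 9 methyl (5E,9E)-2-(diethoxyphosphoryl)-6,10,14-trimethylpentadeca-5,9,13-trienoate; 13 (Z)-3-methyl-6-oxohex-2-enyl acetate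
Product: 15 (2Z,6E,10E,14E)-7-(methoxycarbonyl)-3,11,15,19-tetramethylicosa-2,6,10,14,18-pentaenyl acetate, via lithium phosphonate anion 14 (not isolated)
Conditions: LiHMDS, THF, 0 °C; then 13, 0 °C to rt
Reagents that add atoms: lithium hexamethyldisilazide, [Li+].C[Si](C)(C)[N-][Si](C)(C)C (lithium, in 14 only)
Why: In this Horner-Wadsworth-Emmons olefination the addition of the lithium phosphonate to the unhindered aldehyde is reversible, so elimination should run mainly through the less crowded adduct and place C6 trans to CO2Me (C6 and C9 cis), any geometric isomer being removed by chromatography.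

Step 9
Reactants: 15 (2Z,6E,10E,14E)-7-(methoxycarbonyl)-3,11,15,19-tetramethylicosa-2,6,10,14,18-pentaenyl acetate
Product: 16 methyl ester-bearing (2Z,6E,10E,14E)-pentaenol (7-(methoxycarbonyl)-3,11,15,19-tetramethylicosa-2,6,10,14,18-pentaen-1-ol)
Conditions: K2CO3 (cat.), MeOH, 0 °C to rt
Reagents that add atoms: none
Why: Base-catalysed transesterification in methanol removes the unhindered acetate, while exchange at the hindered conjugated ester only regenerates the methyl ester.

Step 10
Reactants: 16 methyl ester-bearing (2Z,6E,10E,14E)-pentaenol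
Product: 18 (2Z,6E,10E,14E)-allylic chloride, via alkoxydimethylsulfonium chloride 17 (not isolated)
Conditions: NCS, Me2S, CH2Cl2, -30 °C; then 16, -30 to 0 °C
Reagents that add atoms: N-chlorosuccinimide, O=C1CCC(=O)N1Cl (chlorine); dimethyl sulfide, CSC (in 17 only)
Why: In the Corey-Kim chlorination chloride displaces dimethyl sulfoxide at the primary allylic carbon by SN2 under neutral conditions, which for neryl-type alcohols proceeds without allylic transposition or Z to E scrambling.

Step 11
Reactants: 18 (2Z,6E,10E,14E)-allylic chloride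
Product: 19 (2Z,6E,10E,14E)-7-(methoxycarbonyl)-3,11,15,19-tetramethylicosa-2,6,10,14,18-pentaenyl diphosphate trisammonium salt
Conditions: (n-Bu4N)3HP2O7, MeCN, rt; then cation exchange (ammonium form), NH4HCO3 buffer; cellulose chromatography
Reagents that add atoms: tris(tetrabutylammonium) hydrogen diphosphate, CCCC[N+](CCCC)(CCCC)CCCC.CCCC[N+](CCCC)(CCCC)CCCC.CCCC[N+](CCCC)(CCCC)CCCC.OP(=O)([O-])OP(=O)([O-])[O-]; ammonium hydrogencarbonate, [NH4+].OC(=O)[O-]
Why: SN2 displacement of a primary allylic chloride by the diphosphate anion in acetonitrile is the standard route to allylic diphosphates, Z isomers included, and it leaves the alkene geometry and the methyl ester untouched.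

Step 12
Reactants: 19 (2Z,6E,10E,14E)-7-(methoxycarbonyl)-3,11,15,19-tetramethylicosa-2,6,10,14,18-pentaenyl diphosphate trisammonium salt
Product: 22 methyl (1E,5Z,8R,11E)-5,11-dimethyl-8-[(2E)-6-methylhepta-2,5-dien-2-yl]cyclotetradeca-1,5,11-triene-1-carboxylate, via cisoid allyl cation 20 (not isolated), via macrocyclic C15 cation 21 (not isolated)
Conditions: engineered class one terpene cyclase (purified), MgCl2, HEPES buffer pH 7.5, glycerol, 30 °C, pentane overlay
Reagents that add atoms: none
Why: Proposed new method: magnesium-assisted ionisation of the Z-allylic diphosphate gives the cisoid allyl cation 20, C1 of the C1=C15 alkene adds to C2 to give the tertiary cation 21, and the departed diphosphate or a nearby basic residue removes a C16 proton to give the E C15=C16 alkene of 22. The closest known reaction type is the 1,14-closure of geranylgeranyl diphosphate by class one cembrene-forming diterpene cyclases, where the exocyclic tertiary cation is quenched by proton loss from the carbon that corresponds to C16; cyclases that take neryl or (Z,Z)-farnesyl diphosphate and the known turnover of heteroatom-bearing prenyl diphosphate analogues support a cisoid, ester-bearing substrate, but no enzyme is known for 19, so such a scaffold would have to be widened below C15 for the extra prenyl unit and evolved under GC-MS screening. The one ring closes in a 14-exo-trig mode with respect to the C1=C15 alkene, C15 staying outside the ring. The single new stereocentre C1 (R) is fixed by the fold that the active-site contour forces on the achiral chain, which offers only one face of C1 to C2, and the Z C3=C4 geometry is carried over because the substrate is already cisoid and needs no isomerisation. The step needs attack by C1=C15 rather than C7=C8, C11=C12 or C18=C19 and proton loss from C16 only: the C8 ester makes a cation at C8 untenable and so shuts off the six-membered closure typical of neryl cations, Markovnikov polarisation places the charge on C15, and the remaining choices rest on the protein.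

Step 13
Reactants: 22 methyl (1E,5Z,8R,11E)-5,11-dimethyl-8-[(2E)-6-methylhepta-2,5-dien-2-yl]cyclotetradeca-1,5,11-triene-1-carboxylate
Product: 24 (1E,5Z,8R,11E)-5,11-dimethyl-8-[(2E)-6-methylhepta-2,5-dien-2-yl]cyclotetradeca-1,5,11-triene-1-carboxylic acid (CNP0112585.1), via lithium carboxylate 23 (not isolated)
Conditions: LiOH, THF/MeOH/H2O, 45 °C; then 1 M HCl to pH 3, 0 °C
Reagents that add atoms: lithium hydroxide, [Li+].[OH-] (oxygen of the acid; lithium in 23 only)
Why: Saponification by acyl-oxygen cleavage (BAc2) needs only mild heating for the alpha-branched enoate, and neither the non-acidic C1-H stereocentre nor the isolated and skipped alkenes respond to hydroxide.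

Compound list
1 | (2E,6E)-farnesol | CC(C)=CCC/C(C)=C/CC/C(C)=C/CO | starting material
2 | (2E,6E)-farnesal | CC(C)=CCC/C(C)=C/CC/C(C)=C/C=O | intermediate
3 | (3E,7E)-4,8,12-trimethyltrideca-1,3,7,11-tetraene | CC(C)=CCC/C(C)=C/CC/C(C)=C/C=C | intermediate
4 | 9-[(3E,7E)-4,8,12-trimethyltrideca-3,7,11-trienyl]-9-borabicyclo[3.3.1]nonane | CC(C)=CCC/C(C)=C/CC/C(C)=C/CCB1C2CCCC1CCC2 | intermediate
5 | (3E,7E)-homofarnesol, 4,8,12-trimethyltrideca-3,7,11-trien-1-ol | CC(C)=CCC/C(C)=C/CC/C(C)=C/CCO | intermediate
6 | (3E,7E)-homofarnesyl iodide, (6E,10E)-13-iodo-2,6,10-trimethyltrideca-2,6,10-triene | CC(C)=CCC/C(C)=C/CC/C(C)=C/CCI | intermediate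
7 | methyl 2-(diethoxyphosphoryl)acetate | COC(=O)CP(=O)(OCC)OCC | starting material
8 | sodium enolate of 7 | [Na+].COC(=O)[CH-]P(=O)(OCC)OCC | intermediate
9 | methyl (5E,9E)-2-(diethoxyphosphoryl)-6,10,14-trimethylpentadeca-5,9,13-trienoate (racemic at C8) | CC(C)=CCC/C(C)=C/CC/C(C)=C/CCC(C(=O)OC)P(=O)(OCC)OCC | intermediate
10 | neryl acetate, (Z)-3,7-dimethylocta-2,6-dienyl acetate | CC(C)=CCC/C(C)=C\COC(C)=O | starting material
11 | (Z)-5-(3,3-dimethyloxiran-2-yl)-3-methylpent-2-enyl acetate (racemic) | CC1(C)OC1CC/C(C)=C\COC(C)=O | intermediate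
12 | (Z)-6,7-dihydroxy-3,7-dimethyloct-2-enyl acetate (racemic) | CC(C)(O)C(O)CC/C(C)=C\COC(C)=O | intermediate
13 | (Z)-3-methyl-6-oxohex-2-enyl acetate | O=CCC/C(C)=C\COC(C)=O | intermediate
14 | lithium salt of 9 (carbanion at C8) | [Li+].CC(C)=CCC/C(C)=C/CC/C(C)=C/CC[C-](C(=O)OC)P(=O)(OCC)OCC | intermediate
15 | (2Z,6E,10E,14E)-7-(methoxycarbonyl)-3,11,15,19-tetramethylicosa-2,6,10,14,18-pentaenyl acetate | CC(C)=CCC/C(C)=C/CC/C(C)=C/CC/C(C(=O)OC)=C\CC/C(C)=C\COC(C)=O | intermediate
16 | (2Z,6E,10E,14E)-7-(methoxycarbonyl)-3,11,15,19-tetramethylicosa-2,6,10,14,18-pentaen-1-ol | CC(C)=CCC/C(C)=C/CC/C(C)=C/CC/C(C(=O)OC)=C\CC/C(C)=C\CO | intermediate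
17 | alkoxydimethylsulfonium chloride of 16 | CC(C)=CCC/C(C)=C/CC/C(C)=C/CC/C(C(=O)OC)=C\CC/C(C)=C\CO[S+](C)C.[Cl-] | intermediate
18 | (2Z,6E,10E,14E)-1-chloro-7-(methoxycarbonyl)-3,11,15,19-tetramethylicosa-2,6,10,14,18-pentaene | CC(C)=CCC/C(C)=C/CC/C(C)=C/CC/C(C(=O)OC)=C\CC/C(C)=C\CCl | intermediate
19 | (2Z,6E,10E,14E)-7-(methoxycarbonyl)-3,11,15,19-tetramethylicosa-2,6,10,14,18-pentaenyl diphosphate, trisammonium salt | CC(C)=CCC/C(C)=C/CC/C(C)=C/CC/C(C(=O)OC)=C\CC/C(C)=C\COP(=O)([O-])OP(=O)([O-])[O-].[NH4+].[NH4+].[NH4+] | intermediate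
20 | enzyme-bound cisoid allyl cation (charge on C2/C4) | CC(C)=CCC/C(C)=C/CC/C(C)=C/CC/C(C(=O)OC)=C\CC/C(C)=C\[CH2+] | intermediate
21 | enzyme-bound macrocyclic tertiary cation (charge on C15, C1 R) | CC(C)=CCC[C+](C)[C@H]1C/C=C(/C)CC/C=C(/C(=O)OC)CC/C=C(\C)CC1 | intermediate
22 | methyl (1E,5Z,8R,11E)-5,11-dimethyl-8-[(2E)-6-methylhepta-2,5-dien-2-yl]cyclotetradeca-1,5,11-triene-1-carboxylate | CC(C)=CC/C=C(\C)[C@H]1C/C=C(/C)CC/C=C(/C(=O)OC)CC/C=C(\C)CC1 | intermediate
23 | lithium carboxylate of 24 | CC(C)=CC/C=C(\C)[C@H]1C/C=C(/C)CC/C=C(/C(=O)[O-])CC/C=C(\C)CC1.[Li+] | intermediate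
24 | (1E,5Z,8R,11E)-5,11-dimethyl-8-[(2E)-6-methylhepta-2,5-dien-2-yl]cyclotetradeca-1,5,11-triene-1-carboxylic acid, CNP0112585.1 | CC(C)=CC/C=C(\C)[C@H]1C/C=C(/C)CC/C=C(/C(=O)O)CC/C=C(\C)CC1 | target

Total step count: 13. Longest linear sequence: 11 steps (steps 1-5 and 8-13, from farnesol).

Steps most likely to fail

1. Step 12.
- **Risk:** The protein may fail to ionise or fold the ester-bearing chain productively. Water capture, closure through the C11=C12 or C18=C19 alkene, loss of the wrong proton or poor facial selectivity at C1 could then take over.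
- **Fallback:** Known chemistry only; it sets out from aldehyde 13 and phosphonoacetate 7 and comes back at 22. C1 is set by an auxiliary-controlled alkylation, and the ring is closed at C7=C8 instead of C1-C2.
- **C2-C7 fragment:** Aldehyde 13 is masked with HC(OMe)3 and catalytic pyridinium p-toluenesulfonate in MeOH as acetal acetate F1. It is transesterified (K2CO3, MeOH) to Z allylic alcohol F2. An Appel reaction (CBr4, PPh3, 2,6-lutidine, CH2Cl2, -20 °C) converts this into Z allylic bromide F3.
- **C14, C1 and C15-C19 fragment:** But-3-yn-1-ol undergoes zirconium-catalysed carboalumination (Me3Al, Cp2ZrCl2, CH2Cl2) to alkenylalane F4. This couples with prenyl chloride under Pd(PPh3)4 in THF to give dienol F5, which holds the E C15=C16 alkene already in place. Oxidation (TEMPO, PhI(OAc)2, MeCN/H2O) gives dienoic acid F6, PivCl/Et3N gives mixed anhydride F7, and (R)-4-benzyloxazolidin-2-one with LiCl gives imide F8.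
- **Setting C1:** Evans alkylation (NaHMDS, THF, -78 °C, then F3) should take place at the alpha carbon C1 of the chelated Z(O)-dienolate, on the face remote from the benzyl group. This is a known way to alpha-allylated beta,gamma-unsaturated acid derivatives and should give alkylated imide F9 with C1 R. LiBH4/MeOH in Et2O releases the auxiliary and gives primary alcohol F10, and a second Appel reaction gives C14 bromide F11.
- **C9-C13 fragment and coupling:** Commercial 5-bromo-2-methylpent-2-ene is oxidised at its E methyl group (SeO2 cat., t-BuOOH, CH2Cl2; Riley oxidation) to E allylic alcohol F12 and brominated (CBr4, PPh3) to dibromide F13. Bromide F11 is converted with Mg in THF into Grignard reagent F14. This is coupled with F13 at the more reactive allylic carbon C13 (Li2CuCl4 cat., THF, -78 to -20 °C) to give C9 bromide F15.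
- **Ring closure:** Enolate 8 (from 7 and NaH in DMF) is alkylated by F15 to phosphonate acetal F16. Mild hydrolysis (pyridinium p-toluenesulfonate, acetone/H2O, 40 °C) gives phosphonate aldehyde F17. An intramolecular HWE reaction under Masamune-Roush conditions (LiCl, DBU, MeCN, high dilution) closes the 14-membered ring to 22.

2. Step 8.
- **Risk:** The alpha-branched phosphonate may erode the E/Z selectivity of the olefination, and the isomers may be hard to separate on a greasy C25 chain.
- **Fallback:** Stereospecific cross-coupling replaces the olefination with the branched phosphonate. It sets out from borane 4 and aldehyde 13 and comes back at 15, so the oxidative half of step 3 and steps 4 and 5 fall away.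
- **Sequence:** Commercial methyl (triphenylphosphoranylidene)acetate is brominated with NBS in CH2Cl2 at -20 °C to bromo ylide F18. Its Wittig reaction with 13 should give Z alpha-bromo enoate F19 with bromine on the side of C6.
- **Coupling:** A B-alkyl Suzuki-Miyaura coupling of 4 with F19 (PdCl2(dppf), AsPh3, Cs2CO3, DMF/THF/H2O, rt) then replaces bromine by C9 with retention and gives 15. The activated C-Br bond should add to zerovalent palladium well before the trisubstituted allylic acetate ionises.

3. Step 11.
- **Risk:** Solvolysis, allylic transposition or Z to E scrambling of the chloride may occur during the displacement, and the amphiphilic salt may be lost on ion exchange.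
- **Fallback:** The oxygen of the alcohol is phosphorylated instead of displacing at carbon. It sets out from 16 and comes back at 19, so step 10 falls away.
- **Sequence:** Alcohol 16 is treated with bis(triethylammonium) hydrogen phosphate and trichloroacetonitrile in MeCN at rt. This gives allylic monophosphate F20 and, by a second condensation of F20 with phosphate in the same flask, the diphosphate. Exchange to the ammonium form and chromatography on cellulose should give 19 with the C2-O bond never broken.

Further compounds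
F1 | step 12 | (Z)-6,6-dimethoxy-3-methylhex-2-enyl acetate | COC(OC)CC/C(C)=C\COC(C)=O
F2 | step 12 | (Z)-6,6-dimethoxy-3-methylhex-2-en-1-ol | COC(OC)CC/C(C)=C\CO
F3 | step 12 | (Z)-1-bromo-6,6-dimethoxy-3-methylhex-2-ene | COC(OC)CC/C(C)=C\CBr
F4 | step 12 | dimethylaluminium (E)-4-(dimethylalumanyl)-3-methylbut-3-en-1-olate | C[Al](C)OCC/C(C)=C/[Al](C)C
F5 | step 12 | (E)-3,7-dimethylocta-3,6-dien-1-ol | CC(C)=CC/C=C(\C)CCO
F6 | step 12 | (E)-3,7-dimethylocta-3,6-dienoic acid | CC(C)=CC/C=C(\C)CC(=O)O
F7 | step 12 | (E)-3,7-dimethylocta-3,6-dienoic pivalic anhydride | CC(C)=CC/C=C(\C)CC(=O)OC(=O)C(C)(C)C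
F8 | step 12 | (R)-4-benzyl-3-[(E)-3,7-dimethylocta-3,6-dienoyl]oxazolidin-2-one | CC(C)=CC/C=C(\C)CC(=O)N1C(=O)OC[C@H]1Cc1ccccc1
F9 | step 12 | (R)-4-benzyl-3-{(2R,3E)-2-[(Z)-6,6-dimethoxy-3-methylhex-2-enyl]-3,7-dimethylocta-3,6-dienoyl}oxazolidin-2-one | CC(C)=CC/C=C(\C)[C@H](C(=O)N1C(=O)OC[C@H]1Cc1ccccc1)C/C=C(/C)CCC(OC)OC
F10 | step 12 | (2R,3E)-2-[(Z)-6,6-dimethoxy-3-methylhex-2-enyl]-3,7-dimethylocta-3,6-dien-1-ol | CC(C)=CC/C=C(\C)[C@H](CO)C/C=C(/C)CCC(OC)OC
F11 | step 12 | (2R,3E)-1-bromo-2-[(Z)-6,6-dimethoxy-3-methylhex-2-enyl]-3,7-dimethylocta-3,6-diene | CC(C)=CC/C=C(\C)[C@H](CBr)C/C=C(/C)CCC(OC)OC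
F12 | step 12 | (E)-5-bromo-2-methylpent-2-en-1-ol | OC/C(C)=C/CCBr
F13 | step 12 | (E)-1,5-dibromo-2-methylpent-2-ene | BrC/C(C)=C/CCBr
F14 | step 12 | Grignard reagent of F11 (magnesium on C14, C1 R) | CC(C)=CC/C=C(\C)[C@H](C[Mg]Br)C/C=C(/C)CCC(OC)OC
F15 | step 12 | open-chain C9 bromide with C7 dimethyl acetal (C1 R; Z C3=C4, E C11=C12, E C15=C16) | CC(C)=CC/C=C(\C)[C@H](CC/C(C)=C/CCBr)C/C=C(/C)CCC(OC)OC
F16 | step 12 | open-chain C8 phosphonoacetate with C7 dimethyl acetal (C1 R, mixture at C8) | CC(C)=CC/C=C(\C)[C@H](CC/C(C)=C/CCC(C(=O)OC)P(=O)(OCC)OCC)C/C=C(/C)CCC(OC)OC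
F17 | step 12 | open-chain C8 phosphonoacetate with C7 aldehyde (C1 R, mixture at C8) | CC(C)=CC/C=C(\C)[C@H](CC/C(C)=C/CCC(C(=O)OC)P(=O)(OCC)OCC)C/C=C(/C)CCC=O
F18 | step 8 | methyl 2-bromo-2-(triphenylphosphoranylidene)acetate | COC(=O)C(Br)=P(c1ccccc1)(c1ccccc1)c1ccccc1
F19 | step 8 | methyl (2Z,6Z)-8-acetoxy-2-bromo-6-methylocta-2,6-dienoate | COC(=O)/C(Br)=C/CC/C(C)=C\COC(C)=O
F20 | step 11 | (2Z,6E,10E,14E)-7-(methoxycarbonyl)-3,11,15,19-tetramethylicosa-2,6,10,14,18-pentaenyl dihydrogen phosphate | CC(C)=CCC/C(C)=C/CC/C(C)=C/CC/C(C(=O)OC)=C\CC/C(C)=C\COP(=O)(O)O
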